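We have no constants for L, Q or J, so we make one from the readings: the relaxation half-life, the time in which J's excess over its resting level halves. We count how many of these half-lives each flask spends hot.

common to all: L 0.010 M
- delta: Q 0.34 mM; temperature 85 °C; run made earlier
- eta: Q 0.75 mM; temperature 102 °C; run made earlier
- Tuesday's: Q 0.500 mM; temperature 115 °C; time 2.0 h
- Wednesday's: Q 0.500 mM; at 90 °C until 1.0 h, from then on at 115 °C; time 2.0 h
- Saturday's: Q 0.500 mM; temperature 90 °C; time 2.0 h

| run | time / h | J / % |
|---|---|---|
| delta | 0.833 | 51.6 |
| delta | 3.00 | 46.5 |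
| delta | 4.00 | 44.3 |
| delta | 6.00 | 41.6 |
| delta | 12.0 | 33.4 |
| eta | 0.417 | 34.2 |
| eta | 0.667 | 32.1 |
| eta | 1.33 | 27.6 |
| eta | 2.50 | 23.3 |
| eta | 5.00 | 20.1 |

(scatter of a reading: 0.5 percentage points)

- what was read earlier has a scatter of 0.5 percentage points, one standard deviation
- a reading or a percentage of J counts all its forms, free or not

- the flask with the highest amount of J, in percent of the L charged ("all alike" if they lie within 1.5 percentage points) (Tuesday's / Wednesday's / Saturday's / all alike)
- final J, as a percentage of the L charged, in Tuesday's
- final J, as a percentage of the L charged, in Wednesday's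
- final J, as a percentage of the L charged, in Saturday's

We reckon as follows. The eta run appears to level off near its last reading, 20.1%, and we take that as the resting level at every temperature, which is a bold step. Its excess falls between the first and third readings, giving

half-life at 102 °C = 1.00 h

For temperature we compare the early fractional loss of J:

delta: 0.0480 h⁻¹; eta: 0.235 h⁻¹

We credit this whole change to temperature, though Q differs too, and take a constant factor per degree. That gives

half-life at 115 °C = 0.298 h; at 90 °C = 3.07 h

Interpolating the first readings puts J near 46.5% after the first hour at 90 °C. Wednesday's hot hour then counts 3.36 half-lives, so our Wednesday's is 22.7%. A further hour at 90 °C gives our Saturday's, 41.2%, and Tuesday's sits near the resting level.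

The weak link is the delta rate. Its third-to-sixth-hour readings give 0.0371 h⁻¹, which puts Wednesday's at 21.7% by this route; that is an estimate from one pair of readings, not a limit, and we keep our figure.

The forecast says 19% for Tuesday's, 34% for Wednesday's and 40% for Saturday's, with Saturday's highest. It reads J's levelling as fitting “either reversible J loss or a dying catalyst”. On Wednesday's, our figure and the forecast differ by 11 percentage points.

The flasks give 20.2% for Tuesday's, 20.6% for Wednesday's and 41.8% for Saturday's, so Saturday's holds the most J.

    L ⇌ J (K = 1.10, k = 0.0930 min⁻¹, Ea = 105 kJ mol⁻¹, ΔH = −37.0 kJ mol⁻¹)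
    L ⇌ G (K = 3.10, k = 0.00180 min⁻¹, Ea = 109 kJ mol⁻¹, ΔH = −75.0 kJ mol⁻¹)
    L ⇌ E (K = 0.740, k = 0.00150 min⁻¹, Ea = 113 kJ mol⁻¹, ΔH = −55.0 kJ mol⁻¹)
    L + Q → Z (k = 83.0 L mol⁻¹ min⁻¹, Ea = 68.0 kJ mol⁻¹)
    X ⇌ J, rate k5*(cs5 - [J]) while solid is left; crystals form when [J] > cs5 (solubility = 7.40 mM, k = 7.10 min⁻¹)
    (constants at 90 °C)

Saturday's read at 8.0 h takes the same reckoning: counted from the first hour at 90 °C, it spends 2.28 half-lives, which gives J of 25.5%. That flask reads 28.9%.

All runs come from a simulation with made-up constants; noise was put on by code.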